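## The problem

Target 36 is a compact tetracycle. With the numbering C1 (quaternary, geranyl), C2H2, C3H=C4(CH3), C5H, C6H2, C7H, C8(CH3)2, O9, C10=C11(prenyl), C12=O, C13(OH), C14(OH), the rings are cyclohexene ring A (C1–C2–C3–C4–C5–C14), cyclopentane ring B (C5–C6–C7–C13–C14), dihydrofuran ring C (C7–C8–O9–C10–C13) and vinylogous ester ring D (C1–C12–C11–C10–C13–C14); all are cis-fused and meet at the C13–C14 bond, each of these two carbons lying in three rings. Five contiguous stereocentres result (C1, C5, C7, C13, C14): C1 is an all-carbon quaternary centre, and C13 and C14 form a cis ditertiary diol. C1, C5 and C14 have to be correlated by the synthesis; once C5 and C14 are fixed, the cis fusion of rings B and C leaves no freedom at C13 and C7, so these two can be left to a late ring closure. The isolated trisubstituted alkenes of the geranyl and prenyl groups and C3=C4 rule out ozonolysis, hydrogenation, hydroboration and strong protic or halogen electrophiles throughout; the β-hydroxy ketone C14(OH)–C1–C12=O is open to retro-aldol cleavage under base, and the ditertiary diol to cyclic acetal formation and α-ketol shifts. The enabling feature is C14: a tertiary carbinol bonded to the carbonyl-level C13 and to C5, which is allylic to the C3=C4 alkene. Such a γ,δ-unsaturated α-alkoxy acid is the retron of a glycolate ester-enolate Claisen rearrangement, and because the carbinol carbon C3 and the enolate carbon C14 are joined through C2–C1, the ester is a δ-lactone and the rearrangement itself closes ring A.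

## Retrosynthesis

**Rings B and C (36 ⇒ 35 ⇒ 33).** The last cut goes through C7–C13 and C8–O9. Both bonds end on atoms attached to C13, so a ketone at C13 flanked by the enolised C10 oxygen provides electrophile and internal nucleophile, and the C5 prenyl group supplies C6–C8 at its natural oxidation level (Prins addition terminated by oxygen). The neighbouring cuts (C5–C6 with an acrylate, or O9–C10 after an epoxide opening) need a C7 ester or an epoxide that must first be made and then reworked. Hydroxy trione 35 is bicyclic with only three stereocentres (C1, C5, C14). The forward step must activate C13 without protonating the alkenes and needs C6 cis to C13 on ring A. 35 comes from its C14 methoxymethyl ether 33; the acetal is removed before the C13 hydroxyl exists, since next to a free hydroxyl it would tend to close to the cyclic formal.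

**Ring D (33 ⇒ 32 ⇒ 31 ⇒ 30 ⇒ 24 + 28).** Ring D is opened at C11–C12 (Claisen condensation of the C11 enolate of vicinal diketone 32 onto the C12 methyl ester) and then at C10–C13 (addition of acyl anion equivalent 28 to aldehyde 24, oxidation to 31, unmasking). The alternative of building an α-keto ester on C13 and a homoprenyl ketone on C12 needs two separate homologations and two redox adjustments at a hindered ester. Here one reagent brings C10, C11 and the prenyl group, and C12 stays the ester it has been from the start. The precursor 24 is monocyclic; the forward steps need C12 and C13 cis, and a C13 function that is distinguishable from C12.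

**Ring A, the key cut (24 ⇒ 22 ⇒ 19).** Aldehyde 24 is the reduction product of acid 22. In 22 the C5–C14 bond is cut with reconnection of C13 through oxygen to C3, which leads to δ-lactone 19 (ring O–C3–C2–C1–C14–C13). No other cut of ring A forms the congested C14 carbinol, places the C3=C4(CH3) alkene and sets C5 in one event. The precursor has no carbocycle and carries C1 and C3 as its only relevant stereocentres (C14 is erased). The forward reaction is asked to form a bond between two fully substituted or branched carbons, which the intramolecular, concerted nature of the rearrangement allows; it requires the geranyl group on C1 cis to the (E)-alkenyl group on C3.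

**The lactone (19 ⇒ 18 ⇒ 16 ⇒ 9 + 14).** Opening the lactone C–O bond gives hydroxy acid 18, whose C3 carbinol comes from enone 16 by catalyst-controlled reduction. This is preferred to substrate control because C3 is remote from C1. 16 is cut at C3–C4 into Weinreb amide 9 and alkenyl iodide 14. Only C13 is a free acid in 18, so the six-membered lactone can be closed by activation without competition from the C12 ester.

**The quaternary carbon (9 ⇒ 8 ⇒ 7 ⇒ 4 ⇒ 1 + 2 + 5).** Both C1–C bonds to the side chains are cut. The four-carbon unit C12–C1–C14–C13 with its α-hydroxy acid is dimethyl (S)-malate 1, so no one-carbon homologation is needed. The C14 stereocentre, which the key step destroys anyway, directs two successive enolate alkylations at C1 (geranyl bromide 2, then bromoacetamide 5); the order of the two alkylations decides the configuration of C1. A malonate-based assembly would leave the C1/C3 relationship to an unselective lactonisation of two equivalent esters and would require the hydroxy acid to be built afterwards. The two malate esters differ strongly in hindrance once C1 is quaternary, which allows selective hydrolysis at C13 (8 ⇒ 9).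

**The side-chain reagents (14 ⇒ 12 ⇒ 10 + 11; 28 ⇒ 25 + 26).** Iodide 14 is cut at the C–I bond and at C5–C6 to 1-propynylmagnesium bromide 10 and prenyl bromide 11 via enyne 12; the forward hydrometalation must put the metal next to the methyl group. Dithiane 28 is the alkylation product of 1,3-dithiane 25 with bromide 26.

## Roads not taken

**Alternative 1:** Ring A would be closed last, by cutting C6–C7 and C5–C14. A ring D trione A1 with a vinyl ketone arm on C1 would take up malonic acid half thioester A2 under secondary-amine catalysis (decarboxylative Michael addition, C6–C7), and the C4 ketone would then add through C5 to the C14 carbonyl to give ketol A3. Its merits are real: ring D with its prenyl group is in place early, two C–C bonds form in one flask, and no strong base or heat is needed. In these respects it is better than the chosen plan. Against it stand three points. A1 contains three contiguous or cross-conjugated carbonyls (C12, C13, C14) that must be discriminated, and its C1 stereocentre must be made separately and then relay, against or with the catalyst, to C5 and C14 in a flexible chain. A3 is also far from the target: C4 is a ketone instead of the C3=C4(CH3) alkene, C8 and its two methyl groups are missing, and the β-ketol C14(OH)–C5–C4=O invites retro-aldol. The chosen plan sets against the elegance of this annulation that 22 leaves the rearrangement with the ring A alkene, the C5 prenyl group and both carboxyl handles at their final positions, and that C1, C5 and C14 are correlated through one cyclic transition state.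

**Alternative 2:** Rings B and C would be closed by an anionic cascade, cutting C7–C13 and O9–C10. The γ-dienolate of bicyclic vinylogous ester A4 (C14 alkoxide formed first, LiN(iPr)2) opens the side-chain epoxide at C7, and the C8 alkoxide adds to C10 and expels methoxide to give the 13-deoxy tetracycle A5. No carbocation is involved, so the geranyl alkene cannot compete and C7 follows from the epoxide by inversion. In chemoselectivity this is better than the Prins closure chosen here. Its weak points are the site-selective epoxidation of one of four trisubstituted alkenes (or carrying an epoxide through the synthesis), the α- versus γ-reactivity of the dienolate, and above all the missing C13 hydroxyl. That hydroxyl would have to be introduced at a fully substituted ring-fusion carbon of A5 by enolisation at a position where planarisation is strained. The chosen plan has to set its cationic chemoselectivity risk against the fact that the C13 carbinol, C7 and both rings arise together from the unmodified prenyl group.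

**Alternative 3:** Ring B would be built by annulation, cutting C5–C6 and C7–C13. The C5 enolate of enone ketol A6 (LiN(SiMe3)2, C14 alkoxide present) adds to methyl acrylate A7, and the ester enolate closes onto the C13 ketone to give diol ester A8. This forms the C13 carbinol directly and without cations, and the C7 ester is a sensible handle for the dimethyl carbinol C8 and a later addition–elimination at C10. For ring B it is at least as good as the chosen closure. It is weaker elsewhere: A6 is a β-hydroxy ketone that can fragment on enolisation, the facial course at C5 is not secured, and A8 still needs C2=C3–C4=O converted into C2H2–C3=C4(CH3), two methyl additions and ring C closure. Making A6 with C1 and C14 defined is also a problem of the size the chosen key step solves. The chosen plan sets against it a ring A delivered in final form and a shorter sequence after the key step.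

Key step: step 10

Remark on the chemistry: ring D 1,3-dicarbonyl compounds (33–35, F14) are written as the C10 enol; tautomers are not distinguished.
Remark on the chemistry: 9, 16, 18 and 19 are written with the C14 configuration inherited from 1; partial epimerisation at C14 in step 4 would be harmless because C14 becomes trigonal in 20, and 30 is expected as a mixture of C13 epimers that converge in 31.
Abbreviations: geranyl = (2E)-3,7-dimethylocta-2,6-dien-1-yl; prenyl = 3-methylbut-2-en-1-yl.

## Route

Step 1
Reactants: 1 dimethyl (S)-malate; 2 geranyl bromide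
Product: 4 dimethyl (2S,3R)-3-geranyl-2-hydroxybutanedioate, via dilithio malate 3 (not isolated)
Conditions: LiN(iPr)2 (2.2 equiv), THF, −78 to −20 °C; 2, −78 to −10 °C; H2O
Reagents that add atoms: none
Why: Fráter–Seebach alkylation: the chelated dilithium alkoxide enolate 3 should be alkylated by the allylic bromide on the face opposite the C13 ester of the chelate, giving the anti (2S,3R) product. The C1 configuration formed here does not matter, since C1 is enolised again in step 2; C14, taken from the chiral pool, is the controlling centre.

Step 2
Reactants: 4 dimethyl (2S,3R)-3-geranyl-2-hydroxybutanedioate; 5 2-bromo-N-methoxy-N-methylacetamide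
Product: 7 dimethyl (2S,3R)-3-geranyl-2-hydroxy-3-{2-[methoxy(methyl)amino]-2-oxoethyl}butanedioate, via dilithio enolate 6 (not isolated)
Conditions: LiN(iPr)2 (2.3 equiv), THF–DMPU, −78 to −20 °C; 5, −78 to −30 °C; H2O
Reagents that add atoms: none
Why: Second Fráter–Seebach alkylation, now forming the quaternary centre: the chelated tetrasubstituted enolate 6 should be attacked by the activated α-bromo amide from the same face as in step 1. With geranyl introduced first and the C2–C3 unit second, C1 is formed as drawn (the reverse order would give the epimer). The amide is less acidic than a bromo ketone or ester, which limits proton transfer, and its carbonyl is not acylating toward the alkoxide at low temperature.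

Step 3
Reactants: 7 dimethyl (2S,3R)-3-geranyl-2-hydroxy-3-{2-[methoxy(methyl)amino]-2-oxoethyl}butanedioate
Product: 8 dimethyl (2S,3R)-3-geranyl-2-(methoxymethoxy)-3-{2-[methoxy(methyl)amino]-2-oxoethyl}butanedioate
Conditions: MOMCl, iPr2NEt, n-Bu4NI (cat.), CH2Cl2, 0 to 40 °C
Reagents that add atoms: chloromethyl methyl ether, COCCl
Why: O-Alkylation of the hindered secondary carbinol by the reactive chloromethyl ether under amine base touches no enolisable position. The small, base-stable acetal is the non-migrating oxygen substituent wanted on the Claisen enolate.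

Step 4
Reactants: 8 dimethyl (2S,3R)-3-geranyl-2-(methoxymethoxy)-3-{2-[methoxy(methyl)amino]-2-oxoethyl}butanedioate
Product: 9 (2S,3R)-3-geranyl-4-methoxy-2-(methoxymethoxy)-3-{2-[methoxy(methyl)amino]-2-oxoethyl}-4-oxobutanoic acid (C13 acid, C12 methyl ester)
Conditions: LiOH·H2O (1.5 equiv), THF–H2O, 0 °C to rt; 1 M HCl to pH 3, 0 °C
Reagents that add atoms: lithium hydroxide, [Li+].[OH-]
Why: Chemoselective saponification: hydroxide should attack the α-alkoxy ester at C13, whereas the C12 ester sits on the quaternary C1 (pivalate-like) and the Weinreb amide resists hydroxide at this temperature. C13 becomes the only free acid, which differentiates the two malate carbonyls for steps 7 and 9.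

Step 5
Reactants: 10 1-propynylmagnesium bromide; 11 prenyl bromide
Product: 12 6-methylhept-5-en-2-yne
Conditions: CuBr·SMe2 (5 mol %), THF, 0 °C to rt
Reagents that add atoms: none
Why: Alkynyl–allyl cross-coupling catalysed by monovalent copper; substitution should occur mainly at the unhindered CH2 of the primary allylic bromide to give the skipped enyne.

Step 6
Reactants: 12 6-methylhept-5-en-2-yne
Product: 14 (2E)-2-iodo-6-methylhepta-2,5-diene, via alkenylzirconocene 13 (not isolated)
Conditions: Cp2Zr(H)Cl (1.5 equiv), THF, rt to 40 °C; I2, 0 °C
Reagents that add atoms: iodine, [I][I]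
Why: Hydrozirconation–iodination: syn addition of Zr–H, equilibrated by the slight excess of hydride, should place zirconium on the less hindered methyl-bearing carbon (13), and iodinolysis with retention gives the (E)-iodide. The trisubstituted alkene is inert to the zirconium hydride under these conditions.

Step 7
Reactants: 14 (2E)-2-iodo-6-methylhepta-2,5-diene; 9 (2S,3R)-3-geranyl-4-methoxy-2-(methoxymethoxy)-3-{2-[methoxy(methyl)amino]-2-oxoethyl}-4-oxobutanoic acid
Product: 16 (2S,3R)-3-geranyl-3-[(3E)-3,7-dimethyl-2-oxoocta-3,6-dien-1-yl]-4-methoxy-2-(methoxymethoxy)-4-oxobutanoic acid (C3 enone), via alkenyllithium 15 (not isolated)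
Conditions: 14, t-BuLi (2.0 equiv), Et2O, −78 °C; 9, LiN(SiMe3)2 (1.05 equiv), THF, −78 °C; combine, −78 to −40 °C; 1 M HCl, 0 °C
Reagents that add atoms: none
Why: Weinreb ketone synthesis: iodine–lithium exchange gives 15 with retention of alkene geometry, and 15 should add once to the amide through the chelated tetrahedral intermediate. The C13 acid is protected in the flask as its lithium carboxylate and the C12 ester is shielded by the quaternary C1, so the (E)-enone forms only at C3 and never meets aqueous base.

Step 8
Reactants: 16 (2S,3R)-3-geranyl-3-[(3E)-3,7-dimethyl-2-oxoocta-3,6-dien-1-yl]-4-methoxy-2-(methoxymethoxy)-4-oxobutanoic acid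
Product: 18 (2S,3R)-3-geranyl-3-[(2S,3E)-2-hydroxy-3,7-dimethylocta-3,6-dien-1-yl]-4-methoxy-2-(methoxymethoxy)-4-oxobutanoic acid, via acyloxyborane 17 (not isolated)
Conditions: catecholborane (1.1 equiv), CH2Cl2, 0 °C to rt; (R)-2-methyl-CBS-oxazaborolidine (0.2 equiv), catecholborane (1.6 equiv), toluene, −78 °C; MeOH, pH 7 buffer
Reagents that add atoms: none
Why: Corey–Bakshi–Shibata reduction: the acid is first masked as acyloxyborane 17, then the (R)-catalyst should deliver hydride to the enone carbonyl with the alkenyl group as the large and the CH2 group as the small substituent. This gives the (S)-carbinol at C3 under catalyst control with 1,2-selectivity at −78 °C; the neutral work-up returns the acid without exposing the γ-hydroxy ester to base.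

Step 9
Reactants: 18 (2S,3R)-3-geranyl-3-[(2S,3E)-2-hydroxy-3,7-dimethylocta-3,6-dien-1-yl]-4-methoxy-2-(methoxymethoxy)-4-oxobutanoic acid
Product: 19 methyl (3S,4R,6S)-4-geranyl-3-(methoxymethoxy)-6-[(2E)-6-methylhepta-2,5-dien-2-yl]-2-oxooxane-4-carboxylate (δ-lactone)
Conditions: EDC·HCl, DMAP, CH2Cl2 (0.02 M), 0 °C to rt
Reagents that add atoms: none
Why: Carbodiimide (Steglich-type) lactonisation: only C13 is a free acid and is activated, so the C3 hydroxyl closes the six-membered lactone with retention at C3. The unactivated, hindered C12 methyl ester cannot compete to give the five-membered lactone, and the ring places the geranyl group on C1 cis to the alkenyl group on C3.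

Step 10
Reactants: 19 methyl (3S,4R,6S)-4-geranyl-3-(methoxymethoxy)-6-[(2E)-6-methylhepta-2,5-dien-2-yl]-2-oxooxane-4-carboxylate
Product: 22 (1R,2S,6R)-6-geranyl-6-(methoxycarbonyl)-1-(methoxymethoxy)-3-methyl-2-prenylcyclohex-3-ene-1-carboxylic acid, via silyl ketene acetal 20 (not isolated), via trimethylsilyl ester 21 (not isolated)
Conditions: LiN(iPr)2 (1.4 equiv), Me3SiCl–Et3N (3 equiv each), THF, −78 °C to rt; toluene, 100 °C; 1 M HCl, THF, 0 °C
Reagents that add atoms: none
Why: LiN(iPr)2 removes the C14 hydrogen in the presence of Me3SiCl, and the lactone enolate is trapped on oxygen as ketene acetal 20, whose C13=C14 geometry is fixed by the ring. On heating, the allyl vinyl ether C14=C13–O–C3–C4=C5 undergoes a suprafacial [3,3] shift (Ireland–Claisen rearrangement) to silyl ester 21, hydrolysed to 22 on work-up. The closest known reaction type is the Ireland–Claisen rearrangement of six-membered alkenyl lactone silyl ketene acetals to carbocyclic acids, which proceeds through boat transition states. Ring A is closed by the new C5–C14 bond while C3–O breaks; the mode of closure is sigmatropic ring reorganisation through a boat, because the two-atom tether C2–C1 between C3 and C14 forbids a chair and enforces a bicyclo[2.2.2]octane-like array with C3 and C14 as bridgeheads. C14 is attacked on the lactone face that carries the alkenyl group, so the C3 configuration from step 8 fixes C14. At C5 the (E)-C4=C5 geometry puts hydrogen on the inner and C6 on the outer position of the boat, which places C6 cis to C13. Since geranyl on C1 is cis to the alkenyl group in 19, C12 ends up cis to C13 and C6, the all-cis arrangement that rings D and B need; the C14 configuration of 19 is erased in 20 and is irrelevant. The step needs enolisation at C14 only (the sole α-hydrogen, the C12 ester having none) and a ketene acetal that survives until it rearranges, which the internal silyl chloride quench and the chelating α-acetal oxygen should secure.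

Step 11
Reactants: 22 (1R,2S,6R)-6-geranyl-6-(methoxycarbonyl)-1-(methoxymethoxy)-3-methyl-2-prenylcyclohex-3-ene-1-carboxylic acid
Product: 24 methyl (1R,5S,6R)-6-formyl-1-geranyl-6-(methoxymethoxy)-4-methyl-5-prenylcyclohex-3-ene-1-carboxylate (C13 aldehyde), via acyl imidazolide 23 (not isolated)
Conditions: 1,1′-carbonyldiimidazole, THF, rt to 40 °C; (i-Bu)2AlH (1.2 equiv), toluene, −78 °C; aq. potassium sodium tartrate
Reagents that add atoms: none
Why: Activation as acyl imidazolide 23 and hydride reduction at −78 °C should stop at the aldehyde, because the tetrahedral aluminate is stable in the cold. The activation is free of chloride and acid, which protects the neighbouring acetal, and the C12 ester on the quaternary C1 is far less electrophilic than the imidazolide.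

Step 12
Reactants: 25 1,3-dithiane; 26 5-bromo-2-methylpent-2-ene
Product: 28 2-(4-methylpent-3-en-1-yl)-1,3-dithiane, via 2-lithio-1,3-dithiane 27 (not isolated)
Conditions: n-BuLi, THF, −30 °C; 26, −78 to 0 °C
Reagents that add atoms: none
Why: Corey–Seebach alkylation of the lithiated dithiane with a primary homoallylic bromide gives the acyl anion equivalent that carries C10, C11 and the prenyl group of ring D.

Step 13
Reactants: 28 2-(4-methylpent-3-en-1-yl)-1,3-dithiane; 24 methyl (1R,5S,6R)-6-formyl-1-geranyl-6-(methoxymethoxy)-4-methyl-5-prenylcyclohex-3-ene-1-carboxylate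
Product: 30 the secondary alcohol from addition of the dithiane carbon to the aldehyde of 24 (C13 carbinol bearing the 2-(4-methylpent-3-en-1-yl)-1,3-dithian-2-yl group; other centres as in 24), via lithiated dithiane 29 (not isolated)
Conditions: n-BuLi, THF, −20 °C; 24, −78 °C; AcOH, −78 °C
Reagents that add atoms: none
Why: Corey–Seebach addition of acyl anion equivalent 29 to the non-enolisable aldehyde forms the C10–C13 bond. The cold acetic acid quench should keep the alkoxide from closing onto the C12 ester, and the C13 configuration is irrelevant because the carbinol is oxidised next.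

Step 14
Reactants: 30 the C13 carbinol with the dithiane at C10
Product: 31 the corresponding C13 ketone (2-acyl-1,3-dithiane; other centres as in 24)
Conditions: Dess–Martin periodinane, NaHCO3, CH2Cl2, 0 °C to rt
Reagents that add atoms: none
Why: Dess–Martin oxidation of the hindered secondary carbinol under buffered, anhydrous conditions, which thioacetals and trisubstituted alkenes tolerate. It removes the hydroxyl that could lactonise onto C12.

Step 15
Reactants: 31 the C13 ketone with the dithiane at C10
Product: 32 methyl (1R,5S,6R)-1-geranyl-6-(methoxymethoxy)-4-methyl-6-(6-methyl-2-oxohept-5-enoyl)-5-prenylcyclohex-3-ene-1-carboxylate (C13/C10 vicinal diketone)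
Conditions: PhI(OCOCF3)2, NaHCO3, MeCN–H2O (9:1), 0 °C
Reagents that add atoms: water, O
Why: Oxidative dethioacetalisation with the trivalent iodine reagent in buffered aqueous acetonitrile should unmask the C10 ketone of the acyl dithiane within minutes. Isolated trisubstituted alkenes and the acetal survive these conditions, and the diketone is used at once.

Step 16
Reactants: 32 methyl (1R,5S,6R)-1-geranyl-6-(methoxymethoxy)-4-methyl-6-(6-methyl-2-oxohept-5-enoyl)-5-prenylcyclohex-3-ene-1-carboxylate
Product: 33 cis-fused bicyclic trione (rings A and D; C12 ketone, C11 prenyl, C10 enol, C13 ketone, C14 methoxymethyl ether, C1 geranyl, C5 prenyl)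
Conditions: LiN(SiMe3)2 (2.2 equiv), THF, −78 to 0 °C; 1 M HCl, 0 °C
Reagents that add atoms: none
Why: Intramolecular Claisen (Dieckmann-type) condensation: C11 is the only enolisable position, and its enolate should acylate the C12 ester in a 6-(enolendo)-exo-trig closure of ring D, the second equivalent of base holding the product as its stabilised enolate. C13 has no hydrogen on either side, so neither acyloin isomerisation nor β-elimination of the C14 oxygen can interfere.

Step 17
Reactants: 33 bicyclic trione with C14 methoxymethyl ether
Product: 35 bicyclic hydroxy trione (as 33, free tertiary hydroxyl at C14), via bipyridinium salt 34 (not isolated)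
Conditions: Me3SiOSO2CF3 (4 equiv), 2,2′-bipyridyl (6 equiv), CH2Cl2, 0 °C to rt; H2O
Reagents that add atoms: none
Why: Silyl triflate–bipyridyl acetal cleavage: the silyl triflate activates the methoxy oxygen and the pyridine nitrogen displaces it at the acetal carbon, giving salt 34 (the enol being silylated in passing), which water hydrolyses to the free alcohol. The medium is buffered and non-protic, which spares the alkenes, and the acetal is removed now because no neighbouring hydroxyl is present that could trap it as a cyclic formal.

Step 18
Reactants: 35 bicyclic hydroxy trione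
Product: 36 target tetracycle (CNP0323114.1)
Conditions: Me2AlCl (3.5 equiv), CH2Cl2, −78 to −20 °C; aq. potassium sodium tartrate
Reagents that add atoms: none
Why: Lewis acid-promoted Prins cyclisation terminated by oxygen: Me2AlCl turns the enol and the C14 hydroxyl into aluminium alkoxides (protons leave as methane, so no Brønsted acid reaches the alkenes), and the C14 alkoxide chelates and activates the C13 ketone. C7 of the cis-disposed C5 prenyl group should add to C13 in a 5-exo closure of ring B, necessarily cis-fused and on the C5 side, which sets the C13 carbinol cis to the C14 oxygen. The tertiary C8 cation is captured by the C10 enolate oxygen to close ring C, possible only when C8 is cis to C10, which fixes C7.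

## Compound list

1 | dimethyl (S)-malate, dimethyl (2S)-2-hydroxybutanedioate | COC(=O)C[C@H](O)C(=O)OC | starting material
2 | geranyl bromide, (2E)-1-bromo-3,7-dimethylocta-2,6-diene | CC(C)=CCC/C(C)=C/CBr | starting material
3 | dilithio malate (C14 lithium alkoxide, lithium enolate of the C12 ester of 1) | COC(O[Li])=C[C@H](O[Li])C(=O)OC | intermediate (not isolated)
4 | dimethyl (2S,3R)-3-geranyl-2-hydroxybutanedioate | CC(C)=CCC/C(C)=C/C[C@H]([C@H](O)C(=O)OC)C(=O)OC | intermediate
5 | 2-bromo-N-methoxy-N-methylacetamide | CON(C)C(=O)CBr | starting material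
6 | dilithio enolate of 4 (C14 lithium alkoxide, C12 ester enolate) | CC(C)=CCC/C(C)=C/CC([C@H](O[Li])C(=O)OC)=C(OC)O[Li] | intermediate (not isolated)
7 | dimethyl (2S,3R)-3-geranyl-2-hydroxy-3-{2-[methoxy(methyl)amino]-2-oxoethyl}butanedioate | CC(C)=CCC/C(C)=C/C[C@@]([C@H](O)C(=O)OC)(C(=O)OC)CC(=O)N(C)OC | intermediate
8 | dimethyl (2S,3R)-3-geranyl-2-(methoxymethoxy)-3-{2-[methoxy(methyl)amino]-2-oxoethyl}butanedioate | CC(C)=CCC/C(C)=C/C[C@@]([C@H](OCOC)C(=O)OC)(C(=O)OC)CC(=O)N(C)OC | intermediate
9 | (2S,3R)-3-geranyl-4-methoxy-2-(methoxymethoxy)-3-{2-[methoxy(methyl)amino]-2-oxoethyl}-4-oxobutanoic acid | CC(C)=CCC/C(C)=C/C[C@@]([C@H](OCOC)C(O)=O)(C(=O)OC)CC(=O)N(C)OC | intermediate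
10 | 1-propynylmagnesium bromide | CC#C[Mg]Br | starting material
11 | prenyl bromide, 1-bromo-3-methylbut-2-ene | CC(C)=CCBr | starting material
12 | 6-methylhept-5-en-2-yne | CC#CCC=C(C)C | intermediate
13 | chlorobis(cyclopentadienyl)[(2E)-6-methylhepta-2,5-dien-2-yl]zirconium | Cl[Zr](C1C=CC=C1)(C1C=CC=C1)/C(C)=C/CC=C(C)C | intermediate (not isolated)
14 | (2E)-2-iodo-6-methylhepta-2,5-diene | I/C(C)=C/CC=C(C)C | intermediate
15 | [(2Z)-6-methylhepta-2,5-dien-2-yl]lithium | [Li]/C(C)=C/CC=C(C)C | intermediate (not isolated)
16 | (2S,3R)-3-geranyl-3-[(3E)-3,7-dimethyl-2-oxoocta-3,6-dien-1-yl]-4-methoxy-2-(methoxymethoxy)-4-oxobutanoic acid | CC(C)=CCC/C(C)=C/C[C@@]([C@H](OCOC)C(O)=O)(C(=O)OC)CC(=O)/C(C)=C/CC=C(C)C | intermediate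
17 | mixed anhydride of 16 with catecholborane (1,3,2-benzodioxaborol-2-yl carboxylate) | CC(C)=CCC/C(C)=C/C[C@@]([C@H](OCOC)C(=O)OB1Oc2ccccc2O1)(C(=O)OC)CC(=O)/C(C)=C/CC=C(C)C | intermediate (not isolated)
18 | (2S,3R)-3-geranyl-3-[(2S,3E)-2-hydroxy-3,7-dimethylocta-3,6-dien-1-yl]-4-methoxy-2-(methoxymethoxy)-4-oxobutanoic acid | CC(C)=CCC/C(C)=C/C[C@@]([C@H](OCOC)C(O)=O)(C(=O)OC)C[C@H](O)/C(C)=C/CC=C(C)C | intermediate
19 | methyl (3S,4R,6S)-4-geranyl-3-(methoxymethoxy)-6-[(2E)-6-methylhepta-2,5-dien-2-yl]-2-oxooxane-4-carboxylate | CC(C)=CCC/C(C)=C/C[C@@]1(C(=O)OC)C[C@@H](/C(C)=C/CC=C(C)C)OC(=O)[C@H]1OCOC | intermediate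
20 | trimethylsilyl ketene acetal of 19 (C13–OSiMe3, C13=C14) | CC(C)=CCC/C(C)=C/C[C@@]1(C(=O)OC)C[C@@H](/C(C)=C/CC=C(C)C)OC(O[Si](C)(C)C)=C1OCOC | intermediate (not isolated)
21 | trimethylsilyl ester of 22 | CC(C)=CCC/C(C)=C/C[C@@]1(C(=O)OC)CC=C(C)[C@H](CC=C(C)C)[C@]1(OCOC)C(=O)O[Si](C)(C)C | intermediate (not isolated)
22 | (1R,2S,6R)-6-geranyl-6-(methoxycarbonyl)-1-(methoxymethoxy)-3-methyl-2-prenylcyclohex-3-ene-1-carboxylic acid | CC(C)=CCC/C(C)=C/C[C@@]1(C(=O)OC)CC=C(C)[C@H](CC=C(C)C)[C@]1(OCOC)C(O)=O | intermediate
23 | acyl imidazolide of 22 | CC(C)=CCC/C(C)=C/C[C@@]1(C(=O)OC)CC=C(C)[C@H](CC=C(C)C)[C@]1(OCOC)C(=O)n2ccnc2 | intermediate (not isolated)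
24 | methyl (1R,5S,6R)-6-formyl-1-geranyl-6-(methoxymethoxy)-4-methyl-5-prenylcyclohex-3-ene-1-carboxylate | CC(C)=CCC/C(C)=C/C[C@@]1(C(=O)OC)CC=C(C)[C@H](CC=C(C)C)[C@]1(OCOC)C=O | intermediate
25 | 1,3-dithiane | C1CSCSC1 | starting material
26 | 5-bromo-2-methylpent-2-ene | CC(C)=CCCBr | starting material
27 | 2-lithio-1,3-dithiane | [Li]C1SCCCS1 | intermediate (not isolated)
28 | 2-(4-methylpent-3-en-1-yl)-1,3-dithiane | CC(C)=CCCC1SCCCS1 | intermediate
29 | 2-lithio-2-(4-methylpent-3-en-1-yl)-1,3-dithiane | CC(C)=CCCC1([Li])SCCCS1 | intermediate (not isolated)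
30 | methyl 1-geranyl-6-{hydroxy[2-(4-methylpent-3-en-1-yl)-1,3-dithian-2-yl]methyl}-6-(methoxymethoxy)-4-methyl-5-prenylcyclohex-3-ene-1-carboxylate (ring centres as in 24, C13 epimers) | CC(C)=CCC/C(C)=C/C[C@@]1(C(=O)OC)CC=C(C)[C@H](CC=C(C)C)[C@]1(OCOC)C(O)C2(CCC=C(C)C)SCCCS2 | intermediate
31 | methyl 1-geranyl-6-(methoxymethoxy)-4-methyl-6-{[2-(4-methylpent-3-en-1-yl)-1,3-dithian-2-yl]carbonyl}-5-prenylcyclohex-3-ene-1-carboxylate (ring centres as in 24) | CC(C)=CCC/C(C)=C/C[C@@]1(C(=O)OC)CC=C(C)[C@H](CC=C(C)C)[C@]1(OCOC)C(=O)C2(CCC=C(C)C)SCCCS2 | intermediate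
32 | methyl (1R,5S,6R)-1-geranyl-6-(methoxymethoxy)-4-methyl-6-(6-methyl-2-oxohept-5-enoyl)-5-prenylcyclohex-3-ene-1-carboxylate | CC(C)=CCC/C(C)=C/C[C@@]1(C(=O)OC)CC=C(C)[C@H](CC=C(C)C)[C@]1(OCOC)C(=O)C(=O)CCC=C(C)C | intermediate
33 | cis-fused rings A and D trione, C10 enol form: C1 geranyl, C5 prenyl, C11 prenyl, C12 and C13 ketones, C14 methoxymethyl ether | CC(C)=CCC/C(C)=C/C[C@@]12CC=C(C)[C@H](CC=C(C)C)[C@]1(OCOC)C(=O)C(O)=C(CC=C(C)C)C2=O | intermediate
34 | N-(alkoxymethyl)-2,2′-bipyridinium triflate of 33 with the C10 enol as trimethylsilyl ether | CC(C)=CCC/C(C)=C/C[C@@]12CC=C(C)[C@H](CC=C(C)C)[C@]1(OC[n+]3ccccc3-c3ccccn3)C(=O)C(O[Si](C)(C)C)=C(CC=C(C)C)C2=O.[O-]S(=O)(=O)C(F)(F)F | intermediate (not isolated)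
35 | cis-fused rings A and D hydroxy trione (as 33 with free C14 hydroxyl) | CC(C)=CCC/C(C)=C/C[C@@]12CC=C(C)[C@H](CC=C(C)C)[C@]1(O)C(=O)C(O)=C(CC=C(C)C)C2=O | intermediate
36 | target CNP0323114.1 | CC(C)=CCC/C(C)=C/C[C@]12CC=C(C)[C@@H]3C[C@@H]4C(C)(C)OC(=C(CC=C(C)C)C1=O)[C@]4(O)[C@@]32O | target

## Step count and least certain steps

Total step count: 18 (steps 5, 6 and 12 prepare the two side-chain reagents). Longest linear sequence: 15 steps from 1 (steps 1–4, 7–11, 13–18).

**Step 10 (key step).** The most likely failure is slow or incomplete removal of the tertiary C14 hydrogen, which is flanked by the quaternary C1 and is pseudo-equatorial in the more stable half-chair of 19. A second failure mode is thermal isomerisation of the O-silyl ketene acetal to a C-silyl lactone before the boat is reached, since the boat has to place the C1 and C3 side chains 1,3-diaxial. The fallback generates the same kind of ketene acetal without any C–H deprotonation. Setting out from 19, the acetal is cleaved with ZnBr2 and n-PrSH to the α-hydroxy lactone F1, and Dess–Martin oxidation gives the α-keto lactone F2, which cannot enolise because C1 is quaternary. Two-electron reduction of the vicinal dicarbonyl with Mg in the presence of Me3SiCl (acyloin-type trapping of the enediolate) gives the bis(silyloxy) ketene acetal F3. This should rearrange through the same boat to the bis-silyl derivative F4 and, after aqueous acid, to the hydroxy acid F5. Methoxymethylation of both oxygen functions (MOMCl, iPr2NEt) gives F6, and cleavage of the labile methoxymethyl ester with LiOH comes back to the route at 22.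

**Step 18.** The process most likely to go wrong is competition between two alkenes for the activated C13 ketone: the first alkene of the geranyl group on C1 is also three bonds from C13 and could add in a bridged mode. Loss of a proton from the C8 cation before capture by O9, or capture by the C14 oxygen, are further risks. The fused closure through the cis C5 prenyl group is expected to win on strain grounds, but this is not secured.

**Step 16.** Acylation at the pivalate-like C12 ester may be slow, and the lithium methoxide set free can then add to the very electrophilic vicinal dione (benzilic ester-type rearrangement or C10–C13 cleavage). The fallback closes ring D by aldol addition to a C12 aldehyde. Setting out from 30, the C13 alkoxide (LiN(SiMe3)2, 1 equiv, 0 °C) is allowed to close onto C12 to give the lactone F7, and (i-Bu)2AlH at −78 °C reduces it to the lactol F8. PhI(OCOCF3)2 unmasks the C10 ketone to give the keto lactol F9. Amine-catalysed aldol addition (pyrrolidine, AcOH) of C11 to the C12 aldehyde, the open form of the lactol, gives the keto diol F10, and 2-iodoxybenzoic acid oxidises both carbinols, coming back to the route at 33.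

**Step 13.** A fully substituted lithiodithiane has to attack an aldehyde on a quaternary carbon. The addition may stall or revert, and if the mixture is warmed to force it, the alkoxide closes onto the C12 ester and blocks the oxidation of step 14. The fallback uses a smaller, sp2-hybridised acyl anion equivalent and adds the prenyl group last. Setting out from 24, 1-ethoxyvinyllithium (ethyl vinyl ether, t-BuLi, −78 °C) gives the carbinol F11; Dess–Martin oxidation gives the α-ethoxy enone F12, and aqueous oxalic acid the methyl diketone F13. LiN(SiMe3)2 closes ring D to the C11-unsubstituted trione F14. Tsuji–Trost allylation (Pd(PPh3)4, prenyl methyl carbonate), in which the soft enolate attacks the unsubstituted allyl terminus, comes back to the route at 33.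

**Step 2.** Alkylation at the fully substituted enolate carbon may be slower than proton transfer from the bromoacetamide or from the product, so that 4 is recovered; warming to compensate invites retro-aldol cleavage of the alkoxide. The fallback uses a more electrophilic α-halo ester and reaches the amide afterwards. Setting out from 4, the dianion is alkylated with allyl bromoacetate to the triester F15, and MOMCl with iPr2NEt gives F16. The allyl ester alone is cleaved with Pd(PPh3)4 and morpholine to the acid F17, and coupling with N,O-dimethylhydroxylamine (EDC·HCl) comes back to the route at 8.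

**Step 8.** Incomplete masking of the carboxyl group would leave an acidic proton that deactivates the oxazaborolidine or opens an uncatalysed, unselective reduction, eroding the configuration at C3; a mismatch with C1 and C14 is a smaller concern. The fallback removes the acid from the reduction. Setting out from 16, esterification with 2-(trimethylsilyl)ethanol (EDC·HCl, DMAP) gives the ester F18, the neutral enone is reduced with the same catalyst to the allylic alcohol F19, and Bu4NF releases the carboxylate, coming back to the route at 18.

## Further compounds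

F1 | step 10 | α-hydroxy lactone (19 without the methoxymethyl group) | CC(C)=CCC/C(C)=C/C[C@@]1(C(=O)OC)C[C@@H](/C(C)=C/CC=C(C)C)OC(=O)[C@H]1O
F2 | step 10 | α-keto lactone (C14 ketone) | CC(C)=CCC/C(C)=C/C[C@@]1(C(=O)OC)C[C@@H](/C(C)=C/CC=C(C)C)OC(=O)C1=O
F3 | step 10 | bis(trimethylsilyloxy) ketene acetal (C13 and C14 silyl ethers, C13=C14) | CC(C)=CCC/C(C)=C/C[C@@]1(C(=O)OC)C[C@@H](/C(C)=C/CC=C(C)C)OC(O[Si](C)(C)C)=C1O[Si](C)(C)C
F4 | step 10 | rearranged C14 silyl ether, C13 silyl ester | CC(C)=CCC/C(C)=C/C[C@@]1(C(=O)OC)CC=C(C)[C@H](CC=C(C)C)[C@]1(O[Si](C)(C)C)C(=O)O[Si](C)(C)C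
F5 | step 10 | ring A hydroxy acid (22 without the methoxymethyl group) | CC(C)=CCC/C(C)=C/C[C@@]1(C(=O)OC)CC=C(C)[C@H](CC=C(C)C)[C@]1(O)C(O)=O
F6 | step 10 | methoxymethyl ester of 22 | CC(C)=CCC/C(C)=C/C[C@@]1(C(=O)OC)CC=C(C)[C@H](CC=C(C)C)[C@]1(OCOC)C(=O)OCOC
F7 | step 16 | cis-fused γ-lactone (C13–O–C12) carrying the dithiane at C10 | CC(C)=CCC/C(C)=C/C[C@@]12CC=C(C)[C@H](CC=C(C)C)[C@]1(OCOC)C(OC2=O)C3(CCC=C(C)C)SCCCS3
F8 | step 16 | lactol of F7 (C12 hemiacetal) | CC(C)=CCC/C(C)=C/C[C@@]12CC=C(C)[C@H](CC=C(C)C)[C@]1(OCOC)C(OC2O)C3(CCC=C(C)C)SCCCS3
F9 | step 16 | keto lactol (C10 ketone, C12 hemiacetal) | CC(C)=CCC/C(C)=C/C[C@@]12CC=C(C)[C@H](CC=C(C)C)[C@]1(OCOC)C(OC2O)C(=O)CCC=C(C)C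
F10 | step 16 | ring D keto diol (C12 and C13 carbinols, C10 ketone, C11 prenyl) | CC(C)=CCC/C(C)=C/C[C@@]12CC=C(C)[C@H](CC=C(C)C)[C@]1(OCOC)C(O)C(=O)C(CC=C(C)C)C2O
F11 | step 13 | C13 carbinol bearing a 1-ethoxyvinyl group | CC(C)=CCC/C(C)=C/C[C@@]1(C(=O)OC)CC=C(C)[C@H](CC=C(C)C)[C@]1(OCOC)C(O)C(=C)OCC
F12 | step 13 | α-ethoxy enone (C13 ketone) | CC(C)=CCC/C(C)=C/C[C@@]1(C(=O)OC)CC=C(C)[C@H](CC=C(C)C)[C@]1(OCOC)C(=O)C(=C)OCC
F13 | step 13 | methyl diketone (C13 and C10 ketones, C11 methyl) | CC(C)=CCC/C(C)=C/C[C@@]1(C(=O)OC)CC=C(C)[C@H](CC=C(C)C)[C@]1(OCOC)C(=O)C(C)=O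
F14 | step 13 | ring D trione without the C11 prenyl group | CC(C)=CCC/C(C)=C/C[C@@]12CC=C(C)[C@H](CC=C(C)C)[C@]1(OCOC)C(=O)C(O)=CC2=O
F15 | step 2 | allyl ester analogue of 7 (C3 allyl ester, free C14 hydroxyl) | CC(C)=CCC/C(C)=C/C[C@@]([C@H](O)C(=O)OC)(C(=O)OC)CC(=O)OCC=C
F16 | step 2 | methoxymethyl ether of F15 | CC(C)=CCC/C(C)=C/C[C@@]([C@H](OCOC)C(=O)OC)(C(=O)OC)CC(=O)OCC=C
F17 | step 2 | C3 carboxylic acid (dimethyl ester at C12 and C13) | CC(C)=CCC/C(C)=C/C[C@@]([C@H](OCOC)C(=O)OC)(C(=O)OC)CC(O)=O
F18 | step 8 | 2-(trimethylsilyl)ethyl ester of 16 | CC(C)=CCC/C(C)=C/C[C@@]([C@H](OCOC)C(=O)OCC[Si](C)(C)C)(C(=O)OC)CC(=O)/C(C)=C/CC=C(C)C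
F19 | step 8 | 2-(trimethylsilyl)ethyl ester of 18 | CC(C)=CCC/C(C)=C/C[C@@]([C@H](OCOC)C(=O)OCC[Si](C)(C)C)(C(=O)OC)C[C@H](O)/C(C)=C/CC=C(C)C
A1 | alternative 1 | ring D trione with vinyl ketone arm on C1 | CC(C)=CCC/C(C)=C/C[C@@]1(CCC(=O)C=C)C(=O)C(=O)C(OC)=C(CC=C(C)C)C1=O
A2 | alternative 1 | malonic acid half thioester, 3-oxo-3-(phenylsulfanyl)propanoic acid | OC(=O)CC(=O)Sc1ccccc1
A3 | alternative 1 | bicyclic (rings A and D) ketol with C4 ketone and thioester arm on C5 | CC(C)=CCC/C(C)=C/C[C@]12CCC(=O)[C@H](CCC(=O)Sc3ccccc3)[C@]2(O)C(=O)C(OC)=C(CC=C(C)C)C1=O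
A4 | alternative 2 | bicyclic vinylogous methyl ester with C14 hydroxyl and C7–C8 epoxide | CC(C)=CCC/C(C)=C/C[C@]12CC=C(C)[C@H](C[C@@H]3OC3(C)C)[C@]2(O)CC(OC)=C(CC=C(C)C)C1=O
A5 | alternative 2 | 13-deoxy tetracycle | CC(C)=CCC/C(C)=C/C[C@]12CC=C(C)[C@@H]3C[C@@H]4C(C)(C)OC(=C(CC=C(C)C)C1=O)[C@@H]4[C@@]32O
A6 | alternative 3 | bicyclic enone ketol (C2=C3–C4=O, C13 ketone, C14 hydroxyl) | CC(C)=CCC/C(C)=C/C[C@]12C=CC(=O)C[C@]2(O)C(=O)C(OC)=C(CC=C(C)C)C1=O
A7 | alternative 3 | methyl acrylate | C=CC(=O)OC
A8 | alternative 3 | tricyclic (rings A, B, D) diol ester with C4 ketone | CC(C)=CCC/C(C)=C/C[C@]12C=CC(=O)[C@@H]3C[C@H](C(=O)OC)[C@](O)(C(OC)=C(CC=C(C)C)C1=O)[C@@]32O
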